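**Assumptions.** The target is read as three (2R,3R)-epicatechin units joined 4β→8 (C4 is R in the top unit and S in the middle unit, trans to the 3-O and to the 2-aryl). The lowest unit has a CH2 at C4, the top unit has free C6 and C8, and every 3-OH is a galloyl ester. Electrophilic aromatic substitution of these 5,7-dibenzyloxy flavans is assumed to favour C8 over C6.

**Retrosynthesis**
- The target comes from global hydrogenolysis of a perbenzylated trimer that still carries one blocking Br. The trimer comes from two TMSOTf-mediated 4β,8 couplings of a C8-blocked 4-alkoxy electrophile, with one Br removal between them. The chain grows from the lowest unit upward.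
- The monomer is 3-O-galloyl epicatechin, made from a catechin-type 2,3-trans flavan by Mitsunobu galloylation with inversion at C3.
- The flavan C-ring is formed by a new cascade on an epoxy carbinol: 6-endo debenzylative epoxide opening plus ionic deoxygenation of C4.
- The epoxy carbinol comes from an aryllithium plus an organocatalytic trans-epoxy aldehyde. The first stereocenters are set in that epoxidation, and the epoxy aldehyde comes from the Wittig product of 3,4-bis(benzyloxy)benzaldehyde.
- Rings are formed in this order: epoxide, then pyran C-ring, then two interflavan C–C bonds.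

---

**Step 1**
Reactants: 1 phloroglucinol; 2 benzyl bromide
Product: 3 1,3,5-tris(benzyloxy)benzene
Conditions: BnBr (3.3 equiv), K2CO3, DMF, 60 °C
Reagents that add atoms: benzyl bromide, BrCc1ccccc1 (compound 2)
Why: Williamson O-benzylation gives the A-ring nucleophile precursor.

**Step 2**
Reactants: 4 3,4-bis(benzyloxy)benzaldehyde; 5 (formylmethylene)triphenylphosphorane
Product: 6 (E)-3-[3,4-bis(benzyloxy)phenyl]propenal
Conditions: toluene, 80 °C, 12 h
Reagents that add atoms: ylide 5, O=CC=P(c1ccccc1)(c1ccccc1)c1ccccc1 (it supplies the CH=CHCHO fragment)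
Why: a Wittig olefination with a stabilized ylide gives the E-enal.

**Step 3**
Reactants: 6; 7 (R)-α,α-diphenylprolinol TMS ether (10 mol %); 8 hydrogen peroxide
Product: 9 (2R,3S)-3-[3,4-bis(benzyloxy)phenyl]oxirane-2-carbaldehyde
Conditions: 7 (10 mol %), 30% aq. H2O2 (1.5 equiv), CH2Cl2, rt, 24 h
Reagents that add atoms: hydrogen peroxide, OO (it supplies the epoxide O)
Why: Iminium–enamine organocatalytic nucleophilic epoxidation (Jørgensen–Hayashi). The catalyst shields one iminium face, so HOO⁻ adds to Cβ on the open face and the enamine then closes the trans-epoxide. This sets C3 (2R→ flavan C3 S) and the Ar-bearing carbon (3S→ flavan C2 R after the later inversion) in >95% ee.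

**Step 4**
Reactants: 3; 9
Product: 10 epoxy carbinol, (2S,3S)-epoxide with the carbinol carbon as an epimeric mixture
Conditions: 3 (1.5 equiv), n-BuLi (1.5 equiv), THF, 0 °C, 1 h; cool to −78 °C, add 9, 1 h; sat. NH4Cl
Reagents that add atoms: none (n-BuLi is only the base)
Why: Ortho-lithiation between two OBn groups, then 1,2-addition to the aldehyde. The new carbinol stereocenter is erased in step 5, so both epimers converge and the epoxide stereocenters are untouched.

**Step 5**
Reactants: 10
Product: 11 5,7,3',4'-tetra-O-benzyl-(+)-catechin, (2R,3S)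
Conditions: BF3·OEt2 (3 equiv), Et3SiH (5 equiv), pentamethylbenzene (3 equiv), CH2Cl2, −78 → 0 °C; NaHCO3 work-up
Reagents that add atoms: none (Et3SiH supplies only hydride)
Why: Proposed new method: BF3 ionizes the electron-rich benzylic epoxide C–O bond. The ortho-OBn oxygen of the A-ring attacks C2 in a 6-endo, inversion-type closure, and the resulting aryl benzyl oxonium loses Bn⁺ to pentamethylbenzene. The very labile 2,4,6-trialkoxybenzylic C4–OH is ionized and reduced by Et3SiH. The closest known reactions are endo epoxy-alcohol cycloetherification, debenzylative cyclization of benzyl ethers onto cations, and Et3SiH ionic deoxygenation of benzylic alcohols. The epoxide carbon bearing the oxygen (flavan C3) keeps its 3S configuration, the benzylic carbon (flavan C2) is inverted to 2R, and the product is the 2,3-trans flavan.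

**Step 6**
Reactants: 11; 12 3,4,5-tris(benzyloxy)benzoic acid
Product: 13 5,7,3',4'-tetra-O-benzyl-(−)-epicatechin 3-(3,4,5-tri-O-benzylgallate), (2R,3R)
Conditions: PPh3 (2 equiv), DIAD (2 equiv), 12 (2 equiv), THF, 0 °C → rt
Reagents that add atoms: tri-O-benzylgallic acid, OC(=O)c1cc(OCc2ccccc2)c(OCc2ccccc2)c(OCc2ccccc2)c1 (compound 12)
Why: Mitsunobu esterification proceeds by SN2 at C3 with inversion (3S→3R), turning the 2,3-trans flavan into the 2,3-cis epicatechin skeleton and installing the galloyl in one step.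

**Step 7**
Reactants: 13; 14 N-bromosuccinimide
Product: 15 8-bromo-13
Conditions: NBS (1.05 equiv), CH2Cl2, −78 °C, 30 min
Reagents that add atoms: NBS, BrN1C(=O)CCC1=O (compound 14)
Why: Electrophilic aromatic bromination occurs at C8, the most nucleophilic A-ring position (between O1 and 7-OBn). The Br blocks self-condensation of this unit when it is later used as the electrophile.

**Step 8**
Reactants: 15; 16 2-(trimethylsilyl)ethanol
Product: 17 4-(2-trimethylsilylethoxy)-8-bromo-13 (C4 ether trans to the 3-O-galloyl)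
Conditions: DDQ (1.5 equiv), 16 (5 equiv), 4 Å MS, CH2Cl2, 0 °C → rt
Reagents that add atoms: 2-(trimethylsilyl)ethanol, C[Si](C)(C)CCO (compound 16)
Why: DDQ abstracts hydride from the benzylic C4–H to give a 5,7-dioxygenated benzylic cation, which the alcohol traps; this is the standard DDQ route to flavan-4-ol ether donors. The C4 configuration is irrelevant because it is ionized again in the next coupling.

**Step 9**
Reactants: 17; 13 (3 equiv, as nucleophile)
Product: 18 dimer, 4β→8 linked, with Br on the middle-unit C8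
Conditions: TMSOTf (0.3 equiv), CH2Cl2, −20 → 0 °C; 17 added slowly to 13
Reagents that add atoms: none (TMSOTf is catalytic and the TMS-ethoxide leaves)
Why: TMSOTf ionizes the 4-OR group. The 3-O-galloyl forms a dioxolenium bridge on the face of the 3-O and 2-aryl, so C8 of 13 attacks C4 from the opposite face (Friedel–Crafts-type SEAr). This sets C4 as S, trans to the 3-O, i.e. 4β; the Br on the middle unit stops self-condensation.

**Step 10**
Reactants: 18
Product: 19 debrominated dimer (free middle-unit C8–H)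
Conditions: H2 (1 atm), 10% Pd/C, Et3N (3 equiv), EtOAc, rt, 2 h
Reagents that add atoms: none (H2 adds only hydrogen)
Why: Base-buffered Pd hydrodebromination cleaves Ar–Br selectively over benzyl ethers and aryl esters, regenerating the C8 nucleophile; no stereocenter is touched.

**Step 11**
Reactants: 19; 17 (1.3 equiv)
Product: 20 perbenzylated trimer, bearing Br on the upper-unit C8
Conditions: TMSOTf (0.3 equiv), CH2Cl2, −20 °C; 17 added slowly to 19
Reagents that add atoms: none
Why: The same anchimerically assisted 4β-selective SEAr couples the middle-unit C8 of 19 to C4 of the upper unit (C4 S); the Br again prevents self-condensation of 17.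

**Step 12**
Reactants: 20
Product: 21 procyanidin C1 3,3',3''-tri-O-gallate (target)
Conditions: H2 (1 atm), Pd(OH)2/C, NaHCO3, THF/MeOH, rt, 24 h
Reagents that add atoms: none (H2 adds only hydrogen)
Why: Global hydrogenolysis removes all 21 benzyl groups and the aryl Br (base buffers the HBr, which could cleave the interflavan bonds), giving the free polyphenol with all stereocenters unchanged.

---

**Compound list**

1 | phloroglucinol | Oc1cc(O)cc(O)c1 | starting material
2 | benzyl bromide | BrCc1ccccc1 | starting material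
3 | 1,3,5-tris(benzyloxy)benzene | c1ccc(COc2cc(OCc3ccccc3)cc(OCc3ccccc3)c2)cc1 | intermediate
4 | 3,4-bis(benzyloxy)benzaldehyde | O=Cc1ccc(OCc2ccccc2)c(OCc2ccccc2)c1 | starting material
5 | (formylmethylene)triphenylphosphorane | O=CC=P(c1ccccc1)(c1ccccc1)c1ccccc1 | starting material
6 | (E)-3-[3,4-bis(benzyloxy)phenyl]propenal | O=C/C=C/c1ccc(OCc2ccccc2)c(OCc2ccccc2)c1 | intermediate
7 | (R)-α,α-diphenylprolinol TMS ether (catalyst) | C[Si](C)(C)OC(c1ccccc1)(c1ccccc1)[C@H]1CCCN1 | starting material (catalyst)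
8 | hydrogen peroxide | OO | starting material
9 | (2R,3S)-3-[3,4-bis(benzyloxy)phenyl]oxirane-2-carbaldehyde | O=C[C@@H]1O[C@H]1c2ccc(OCc9ccccc9)c(OCc9ccccc9)c2 | intermediate
10 | epoxy carbinol (carbinol epimeric) | OC(c1c(OCc9ccccc9)cc(OCc9ccccc9)cc1OCc9ccccc9)[C@@H]2O[C@H]2c3ccc(OCc9ccccc9)c(OCc9ccccc9)c3 | intermediate
11 | 5,7,3',4'-tetra-O-benzyl-(+)-catechin (2R,3S) | O[C@H]1Cc2c(OCc9ccccc9)cc(OCc9ccccc9)cc2O[C@@H]1c3ccc(OCc9ccccc9)c(OCc9ccccc9)c3 | intermediate
12 | 3,4,5-tris(benzyloxy)benzoic acid | OC(=O)c1cc(OCc2ccccc2)c(OCc2ccccc2)c(OCc2ccccc2)c1 | starting material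
13 | tetra-O-benzylepicatechin 3-(tri-O-benzylgallate) (2R,3R) | O=C(O[C@@H]1Cc2c(OCc9ccccc9)cc(OCc9ccccc9)cc2O[C@@H]1c3ccc(OCc9ccccc9)c(OCc9ccccc9)c3)c4cc(OCc9ccccc9)c(OCc9ccccc9)c(OCc9ccccc9)c4 | intermediate
14 | N-bromosuccinimide | BrN1C(=O)CCC1=O | starting material
15 | 8-bromo-13 | O=C(O[C@@H]1Cc2c(OCc9ccccc9)cc(OCc9ccccc9)c(Br)c2O[C@@H]1c3ccc(OCc9ccccc9)c(OCc9ccccc9)c3)c4cc(OCc9ccccc9)c(OCc9ccccc9)c(OCc9ccccc9)c4 | intermediate
16 | 2-(trimethylsilyl)ethanol | C[Si](C)(C)CCO | starting material
17 | 4-(2-TMS-ethoxy)-8-bromo electrophile | O=C(O[C@@H]1[C@@H](OCC[Si](C)(C)C)c2c(OCc9ccccc9)cc(OCc9ccccc9)c(Br)c2O[C@@H]1c3ccc(OCc9ccccc9)c(OCc9ccccc9)c3)c4cc(OCc9ccccc9)c(OCc9ccccc9)c(OCc9ccccc9)c4 | intermediate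
18 | 8-bromo dimer (4β→8) | O=C(O[C@@H]1[C@@H](c2c(OCc9ccccc9)cc(OCc9ccccc9)c3c2O[C@H](c4ccc(OCc9ccccc9)c(OCc9ccccc9)c4)[C@H](OC(=O)c5cc(OCc9ccccc9)c(OCc9ccccc9)c(OCc9ccccc9)c5)C3)c6c(OCc9ccccc9)cc(OCc9ccccc9)c(Br)c6O[C@@H]1c7ccc(OCc9ccccc9)c(OCc9ccccc9)c7)c8cc(OCc9ccccc9)c(OCc9ccccc9)c(OCc9ccccc9)c8 | intermediate
19 | debrominated dimer | O=C(O[C@@H]1[C@@H](c2c(OCc9ccccc9)cc(OCc9ccccc9)c3c2O[C@H](c4ccc(OCc9ccccc9)c(OCc9ccccc9)c4)[C@H](OC(=O)c5cc(OCc9ccccc9)c(OCc9ccccc9)c(OCc9ccccc9)c5)C3)c6c(OCc9ccccc9)cc(OCc9ccccc9)cc6O[C@@H]1c7ccc(OCc9ccccc9)c(OCc9ccccc9)c7)c8cc(OCc9ccccc9)c(OCc9ccccc9)c(OCc9ccccc9)c8 | intermediate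
20 | perbenzylated 8-bromo trimer | O=C(O[C@@H]1[C@@H](c2c(OCc9ccccc9)cc(OCc9ccccc9)c3c2O[C@H](c4ccc(OCc9ccccc9)c(OCc9ccccc9)c4)[C@H](OC(=O)c5cc(OCc9ccccc9)c(OCc9ccccc9)c(OCc9ccccc9)c5)C3)c6c(OCc9ccccc9)cc(OCc9ccccc9)c([C@H]%10c%11c(OCc9ccccc9)cc(OCc9ccccc9)c(Br)c%11O[C@H](c4ccc(OCc9ccccc9)c(OCc9ccccc9)c4)[C@@H]%10OC(=O)c5cc(OCc9ccccc9)c(OCc9ccccc9)c(OCc9ccccc9)c5)c6O[C@@H]1c7ccc(OCc9ccccc9)c(OCc9ccccc9)c7)c8cc(OCc9ccccc9)c(OCc9ccccc9)c(OCc9ccccc9)c8 | intermediate
21 | procyanidin C1 3,3',3''-tri-O-gallate | O=C(O[C@@H]1[C@@H](c2c(O)cc(O)c3c2O[C@H](c2ccc(O)c(O)c2)[C@H](OC(=O)c2cc(O)c(O)c(O)c2)C3)c2c(O)cc(O)c([C@H]3c4c(O)cc(O)cc4O[C@H](c4ccc(O)c(O)c4)[C@@H]3OC(=O)c3cc(O)c(O)c(O)c3)c2O[C@@H]1c1ccc(O)c(O)c1)c1cc(O)c(O)c(O)c1 | target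

---

**Total steps:** 12
**Longest linear sequence:** 11 steps (4 → 6 → 9 → 10 → 11 → 13 → 15 → 17 → 18 → 19 → 20 → 21)

**Three steps most likely to fail**
1. **Step 5 (proposed new cascade).** The aryl epoxide may undergo a Meinwald rearrangement or Et3SiH reduction at C2, and a benzyl cation may alkylate the A-ring. Fallback: use known chemistry and tetra-O-benzylate commercial (+)-catechin (BnBr, K2CO3, DMF) to give 11, which is a chiral-pool entry rather than the organocatalytic one.
2. **Step 6 (Mitsunobu inversion).** Flav-3-ene elimination or sluggish SN2 at the equatorial 3-OH may lower the yield. Fallback: oxidize 11 with Dess–Martin periodinane to the flavan-3-one, reduce with L-Selectride to the 2,3-cis alcohol, then acylate with acid 12 (DCC/DMAP).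
3. **Step 11 (trimer coupling).** The dimer has several free nucleophilic sites (C6 of two units and C8 of the middle unit), so regioselectivity and yield may be poor. Fallback: swap the 4-alkoxy donor for a 4-arylthio donor activated by AgOTf at −78 °C, which changes the leaving group and activation mode.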